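**Plan** (prostanoid numbering: ring C8–C12; C9 = ring C=O, C10 = CBr, C11 = ring CH, C12 = acetoxy carbon, C8 = alkylidene carbon)
1. Retrosynthesis: cut the C12 acetate and C7=C8 (aldol condensation with enal 17), then C10–Br (through the epoxy ketone), then the ring bonds C9–C10 and C11–C12 together. This leaves ethynyltrimethylsilane (C10, C11) and a 1,3-dioxin-4-one that holds C12–C8–C9.
2. Enabling feature: in the cyclopentenone the C9 carbonyl and the C12 tertiary oxygen sit 1,3 across C8, a β-keto acid pattern. As a dioxinone, C12 is an enoate β-carbon that already carries its oxygen and C9 is a lactone carbonyl with an acetal oxygen as leaving group, so an alkyne can be stitched across C12 and C9 while the acetal ketone is extruded.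
3. Forward: cis-3-nonenol → acid → acyl Meldrum's acid → menthone spiro-dioxinone; the nickel-catalysed reductive [3+2] annulation builds the only ring; desilylation and epoxidation/HBr install bromine; aldol with 17 and acetylation/elimination join the ester chain.
4. Stereochemistry: C12 from the menthone acetal (facial control in the annulation); 14Z from the starting alcohol; 5E from cross metathesis; 7E from the thermodynamically controlled E1cB step.

Key step: step 4

Assumption: nickel and alkyne are taken to approach the dioxinone on the face next to the menthane CH2 and away from the isopropyl-bearing carbon; the menthone enantiomer that gives the required C12 configuration through spiro epimer 7 is meant.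

**Step 1**
Reactants: 1 (3Z)-non-3-en-1-ol
Product: 2 (3Z)-non-3-enoic acid
Conditions: TEMPO (cat.), PhI(OAc)2 (2.2 equiv), MeCN/H2O, rt
Reagents that add atoms: water (O)
Why: Oxoammonium (TEMPO) oxidation should take the primary alcohol through the aldehyde hydrate to the acid under near-neutral conditions that leave the Z-alkene unconjugated.

**Step 2**
Reactants: 2 (3Z)-non-3-enoic acid; 3 Meldrum's acid
Product: 4 5-[(3Z)-1-hydroxynon-3-en-1-ylidene]-2,2-dimethyl-1,3-dioxane-4,6-dione
Conditions: DCC, DMAP, CH2Cl2, 0 °C → rt
Reagents that add atoms: none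
Why: Carbodiimide-mediated C-acylation of Meldrum's acid is the standard entry to acyl Meldrum's acids.

**Step 3**
Reactants: 4 acyl Meldrum's acid; 5 menthone (enantiomer chosen for the C12 configuration of 10)
Product: 7 10-methyl-2-[(2Z)-oct-2-en-1-yl]-7-(propan-2-yl)-1,5-dioxaspiro[5.5]undec-2-en-4-one, via acylketene 6 (not isolated)
Conditions: 5 (5 equiv), toluene, 110 °C, N2 sweep; chromatographic separation of the spiro epimers
Reagents that add atoms: none
Why: Thermal retro-[4+2] loss of acetone and CO2 gives acylketene 6, which the excess ketone should trap in a hetero-Diels–Alder reaction; the two spiro epimers are separable and the unwanted one can be re-equilibrated with acid.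

**Step 4**
Reactants: 7 spiro-dioxinone; 8 ethynyltrimethylsilane
Product: 10 (4S)-4-hydroxy-4-[(2Z)-oct-2-en-1-yl]-2-(trimethylsilyl)cyclopent-2-en-1-one, via menthone hemiketal 9 (not isolated)
Conditions: Ni(cod)2 (10 mol%), PBu3 (20 mol%), Et3B (3 equiv), MeOH/THF (1:8), 50 °C, slow addition of 8
Reagents that add atoms: none
Why: Proposed new method: zerovalent nickel should couple the dioxinone C=C and the alkyne by oxidative cyclization, joining the unsubstituted alkyne carbon to C6 of the dioxinone (C11–C12) and leaving nickel on the silicon-bearing carbon; after methanol protonates the nickel enolate, this alkenylnickel adds to the lactone carbonyl (C9–C10), the acetal opens, hemiketal 9 sheds menthone, and Et3B returns divalent nickel to the zerovalent state. The closest known reaction type is the nickel-catalysed reductive [3+2] cycloaddition of enoates with alkynes to cyclopentenones, extended here to a β-oxygenated, β,β-disubstituted enoate whose acylal oxygen is the leaving group. The cyclopentenone ring closes in two stages, an intermolecular C–C coupling and then a 5-exo-trig acyl substitution through a bridged bicyclo[3.2.1] tetrahedral intermediate. The new quaternary centre C12 is controlled by the spiro-menthane acetal, which leaves only the dioxinone face beside the menthane CH2 open. Regioselectivity (silicon next to the carbonyl, hydrogen on C11) should follow from the preference of nickel for the silyl-bearing alkyne carbon, and chemoselectivity over the isolated Z-alkene from the need of nickel for an electron-poor alkene; the acylal character of the dioxinone, which lets this carbon accept cuprates, is what should keep it reactive enough.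

**Step 5**
Reactants: 10 silyl enone
Product: 11 (4S)-4-hydroxy-4-[(2Z)-oct-2-en-1-yl]cyclopent-2-en-1-one
Conditions: K2CO3, MeOH, 0 °C → rt
Reagents that add atoms: none
Why: Conjugate addition of methoxide, desilylation of the resulting α-silyl ketone and β-elimination of methoxide should remove the vinylic silyl group (addition–elimination protodesilylation) without touching the tertiary alcohol.

**Step 6**
Reactants: 11 hydroxy enone
Product: 12 (4S)-4-hydroxy-4-[(2Z)-oct-2-en-1-yl]-6-oxabicyclo[3.1.0]hexan-2-one (epoxide diastereomers)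
Conditions: 30% H2O2, NaOH (cat.), MeOH, 0 °C
Reagents that add atoms: hydrogen peroxide (OO)
Why: Weitz–Scheffer epoxidation attacks only the electron-poor enone C=C and not the isolated Z-alkene, and both epoxide diastereomers converge in step 7.

**Step 7**
Reactants: 12 epoxy ketone
Product: 14 (4S)-2-bromo-4-hydroxy-4-[(2Z)-oct-2-en-1-yl]cyclopent-2-en-1-one, via bromohydrin 13 (not isolated)
Conditions: 48% aq. HBr, acetone, 0 °C → rt
Reagents that add atoms: hydrogen bromide (Br)
Why: Bromide should open the protonated epoxy ketone at the carbon α to the carbonyl and bromohydrin 13 should dehydrate to the 2-bromoenone (halohydrin formation–elimination), which avoids electrophilic bromine that would attack the Z-alkene.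

**Step 8**
Reactants: 15 methyl hex-5-enoate; 16 (2E)-but-2-enal
Product: 17 methyl (5E)-7-oxohept-5-enoate
Conditions: second-generation Hoveyda–Grubbs catalyst (2 mol%), 16 (3 equiv), CH2Cl2, 40 °C
Reagents that add atoms: none
Why: Olefin cross metathesis of a terminal alkene with crotonaldehyde should give the (E)-enal with loss of propene.

**Step 9**
Reactants: 14 bromo hydroxy enone; 17 enal ester
Product: 18 methyl (5E)-7-{(2S)-4-bromo-2-hydroxy-2-[(2Z)-oct-2-en-1-yl]-5-oxocyclopent-3-en-1-yl}-7-hydroxyhept-5-enoate (mixture at the two new centres)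
Conditions: LDA (2.2 equiv), THF, −78 °C; then 17; aq. NH4Cl
Reagents that add atoms: none
Why: Two equivalents of LDA should give the alkoxide/α′-enolate dianion (the alkoxide cannot be expelled as an ester could), which adds 1,2 to the enal in an aldol reaction; the two new centres are removed in step 10.

**Step 10**
Reactants: 18 aldol adduct
Product: 21 methyl (5E,7E)-7-{(2R)-2-acetoxy-4-bromo-2-[(2Z)-oct-2-en-1-yl]-5-oxocyclopent-3-en-1-ylidene}hept-5-enoate, via secondary acetate 19 (not isolated), via dienone alcohol 20 (not isolated)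
Conditions: Ac2O (excess), Et3N, DMAP, CH2Cl2, 0 °C → rt
Reagents that add atoms: acetic anhydride (CC(=O)OC(C)=O)
Why: Acetylation of the secondary aldol hydroxyl and E1cB loss of acetate should give the cross-conjugated dienone, expected mainly as the thermodynamically favoured 7E isomer, and DMAP-catalysed acetylation of the tertiary alcohol then completes the target without disturbing C12.

**Compound list**
1 | (3Z)-non-3-en-1-ol | CCCCC/C=C\CCO | starting material
2 | (3Z)-non-3-enoic acid | CCCCC/C=C\CC(=O)O | intermediate
3 | Meldrum's acid (2,2-dimethyl-1,3-dioxane-4,6-dione) | CC1(C)OC(=O)CC(=O)O1 | starting material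
4 | 5-[(3Z)-1-hydroxynon-3-en-1-ylidene]-2,2-dimethyl-1,3-dioxane-4,6-dione | CCCCC/C=C\CC(O)=C1C(=O)OC(C)(C)OC1=O | intermediate
5 | menthone, trans-5-methyl-2-(propan-2-yl)cyclohexan-1-one (one enantiomer; auxiliary stereochemistry not shown here or in 7, 9 and F1) | O=C1CC(C)CCC1C(C)C | starting material
6 | acylketene (5Z)-undeca-1,5-diene-1,3-dione (not isolated) | CCCCC/C=C\CC(=O)C=C=O | intermediate
7 | 10-methyl-2-[(2Z)-oct-2-en-1-yl]-7-(propan-2-yl)-1,5-dioxaspiro[5.5]undec-2-en-4-one (isopropyl trans to methyl and cis to the lactone oxygen) | O=C1C=C(C/C=C\CCCCC)OC2(O1)CC(C)CCC2C(C)C | intermediate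
8 | ethynyltrimethylsilane | C#C[Si](C)(C)C | starting material
9 | menthone hemiketal of 10 at the tertiary oxygen (not isolated) | CCCCC/C=C\C[C@@]1(OC2(O)CC(C)CCC2C(C)C)C=C([Si](C)(C)C)C(=O)C1 | intermediate
10 | (4S)-4-hydroxy-4-[(2Z)-oct-2-en-1-yl]-2-(trimethylsilyl)cyclopent-2-en-1-one | CCCCC/C=C\C[C@@]1(O)C=C([Si](C)(C)C)C(=O)C1 | intermediate
11 | (4S)-4-hydroxy-4-[(2Z)-oct-2-en-1-yl]cyclopent-2-en-1-one | CCCCC/C=C\C[C@@]1(O)C=CC(=O)C1 | intermediate
12 | (4S)-4-hydroxy-4-[(2Z)-oct-2-en-1-yl]-6-oxabicyclo[3.1.0]hexan-2-one (epoxide diastereomers) | CCCCC/C=C\C[C@@]1(O)C2OC2C(=O)C1 | intermediate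
13 | (4S)-2-bromo-3,4-dihydroxy-4-[(2Z)-oct-2-en-1-yl]cyclopentan-1-one (not isolated) | CCCCC/C=C\C[C@@]1(O)C(O)C(Br)C(=O)C1 | intermediate
14 | (4S)-2-bromo-4-hydroxy-4-[(2Z)-oct-2-en-1-yl]cyclopent-2-en-1-one | CCCCC/C=C\C[C@@]1(O)C=C(Br)C(=O)C1 | intermediate
15 | methyl hex-5-enoate | C=CCCCC(=O)OC | starting material
16 | (2E)-but-2-enal (crotonaldehyde) | C/C=C/C=O | starting material
17 | methyl (5E)-7-oxohept-5-enoate | O=C/C=C/CCCC(=O)OC | intermediate
18 | methyl (5E)-7-{(2S)-4-bromo-2-hydroxy-2-[(2Z)-oct-2-en-1-yl]-5-oxocyclopent-3-en-1-yl}-7-hydroxyhept-5-enoate | CCCCC/C=C\C[C@@]1(O)C=C(Br)C(=O)C1C(O)/C=C/CCCC(=O)OC | intermediate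
19 | 7-acetate of 18 (not isolated) | CCCCC/C=C\C[C@@]1(O)C=C(Br)C(=O)C1C(OC(C)=O)/C=C/CCCC(=O)OC | intermediate
20 | methyl (5E,7E)-7-{(2R)-4-bromo-2-hydroxy-2-[(2Z)-oct-2-en-1-yl]-5-oxocyclopent-3-en-1-ylidene}hept-5-enoate (not isolated) | CCCCC/C=C\C[C@@]1(O)C=C(Br)C(=O)/C1=C/C=C/CCCC(=O)OC | intermediate
21 | methyl (5E,7E)-7-{(2R)-2-acetoxy-4-bromo-2-[(2Z)-oct-2-en-1-yl]-5-oxocyclopent-3-en-1-ylidene}hept-5-enoate | CCCCC/C=C\C[C@@]1(OC(C)=O)C=C(Br)C(=O)/C1=C/C=C/CCCC(=O)OC | target

**Step count and risks**
Total steps: 10. Longest linear sequence: 9 (steps 1–7, 9, 10).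

Steps most likely to fail:

1. Step 4. Oxidative cyclization at the fully substituted, oxygen-bearing enoate carbon may be too slow, so that alkyne oligomerization or reductive alkenylation without ring closure takes over, and the facial selectivity may be insufficient. The fallback uses known chemistry and sets out from 7 (whichever enantiomer gives 2S in F1). Conjugate addition of lithium divinylcuprate (from vinyllithium and CuI, with TMSCl, THF, −78 °C) under the same acetal control should give the vinyl dioxanone (2S)-2-ethenyl-10-methyl-2-[(2Z)-oct-2-en-1-yl]-7-(propan-2-yl)-1,5-dioxaspiro[5.5]undecan-4-one F1. Aminolysis with N,O-dimethylhydroxylamine hydrochloride and i-PrMgCl releases menthone and gives the Weinreb amide (3S,5Z)-3-ethenyl-3-hydroxy-N-methoxy-N-methylundec-5-enamide F2. Vinylmagnesium bromide converts it to the dienone (5S,7Z)-5-ethenyl-5-hydroxytrideca-1,7-dien-3-one F3, and ring-closing metathesis with second-generation Grubbs catalyst closes the cyclopentenone. The fallback comes back to the route at 11.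

2. Step 7. Bromide may open the epoxide at the β-carbon, which after elimination would give the 2-hydroxy enone, and the acid may add to the Z-alkene or ionize the tertiary alcohol. The fallback sets out from 11. Pyridine-catalysed α-iodination (I2, pyridine, CH2Cl2), which tolerates isolated alkenes, should give (4S)-4-hydroxy-2-iodo-4-[(2Z)-oct-2-en-1-yl]cyclopent-2-en-1-one F4. Stannylation with hexamethylditin and Pd(PPh3)4 gives (4S)-4-hydroxy-4-[(2Z)-oct-2-en-1-yl]-2-(trimethylstannyl)cyclopent-2-en-1-one F5, and bromodestannylation with NBS at −78 °C comes back to the route at 14.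

3. Step 9. Dianion formation may be incomplete, or the amide base may add to or degrade the bromoenone, and the aldolate may revert. The fallback sets out from 14. Silylation with TMSOTf and Et3N should give the silyl dienol ether {[(3S)-5-bromo-3-[(2Z)-oct-2-en-1-yl]-3-[(trimethylsilyl)oxy]cyclopenta-1,4-dien-1-yl]oxy}trimethylsilane F6. A Mukaiyama aldol reaction with 17 (BF3·OEt2, CH2Cl2, −78 °C) and mild acidic desilylation comes back to the route at 18.

**Further compounds**
F1 | step 4 | (2S)-2-ethenyl-10-methyl-2-[(2Z)-oct-2-en-1-yl]-7-(propan-2-yl)-1,5-dioxaspiro[5.5]undecan-4-one | O=C1C[C@](C=C)(C/C=C\CCCCC)OC2(O1)CC(C)CCC2C(C)C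
F2 | step 4 | (3S,5Z)-3-ethenyl-3-hydroxy-N-methoxy-N-methylundec-5-enamide | CCCCC/C=C\C[C@@](O)(C=C)CC(=O)N(C)OC
F3 | step 4 | (5S,7Z)-5-ethenyl-5-hydroxytrideca-1,7-dien-3-one | CCCCC/C=C\C[C@@](O)(C=C)CC(=O)C=C
F4 | step 7 | (4S)-4-hydroxy-2-iodo-4-[(2Z)-oct-2-en-1-yl]cyclopent-2-en-1-one | CCCCC/C=C\C[C@@]1(O)C=C(I)C(=O)C1
F5 | step 7 | (4S)-4-hydroxy-4-[(2Z)-oct-2-en-1-yl]-2-(trimethylstannyl)cyclopent-2-en-1-one | CCCCC/C=C\C[C@@]1(O)C=C([Sn](C)(C)C)C(=O)C1
F6 | step 9 | {[(3S)-5-bromo-3-[(2Z)-oct-2-en-1-yl]-3-[(trimethylsilyl)oxy]cyclopenta-1,4-dien-1-yl]oxy}trimethylsilane | CCCCC/C=C\C[C@@]1(O[Si](C)(C)C)C=C(Br)C(O[Si](C)(C)C)=C1
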